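## Structural features

The target is a linear octa(aryl ether): eight benzene rings A–H joined only by seven diaryl ether oxygens, with twenty-one free phenolic hydroxyls and no C–C bond between rings. It has no stereocentre, so no configuration has to be set and the whole problem is regiochemical. Ring A is a 2,4,6-trihydroxyphenyl ether, ring B is 1,3,4,5-tetraoxygenated (C1–O–A, C3/C4–OH, C5–O–C), rings D and F are hydroquinone diethers (ether oxygens at C1 and C4) with hydroxyls at C3 and C5, and ring H is a 3,4,5-trihydroxyphenyl ether. Rings C, E and G are pentaoxygenated, with five contiguous oxygens (C1 ether to the preceding ring, C2 ether to the following ring, C3–C5 hydroxyl) and a single C6–H. The fragile elements are the free pyrogallol and hydroxyhydroquinone units, which air oxidises to quinones as soon as base is present, so every hydroxyl must stay masked until a neutral last step; the diaryl ethers are robust. The real difficulty lies in the three pentaoxygenated rings, where every oxygen must be differentiated and each ether bond is flanked by two ortho oxygens. The key step exploits ring C: C2–C5 with their oxygens map onto the four carbons of a squarate, and C1 (with the ether oxygen to ring B) plus C6–H map onto a two-carbon aryloxyvinyl unit, so that ring expansion delivers the ring with C2–OH as its only free phenol. Rings E and G stand in the same relation to rings D and F, so the construction can be repeated.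

## Logic of the disconnections

**51 from 50.** The nineteen benzylic C–O bonds are cut last. Benzyl is the one group that leaves under neutral, non-oxidising conditions, which the oxidation-prone polyphenol requires, and the cut turns a polar polyphenol into a lipophilic compound that can be chromatographed. The forward step demands that 50 holds no silyl ether and no formyl group.

**50 from 48, and 48 from 47 plus 25.** On ring H the C4–O bond is traced back to a C4–CHO bond and the O–Si bond on ring G is restored; then the ether bond between O2 of ring G and C1 of ring H is cut. The formyl group does double duty: it activates the bromide of 25 for C–O coupling and is a latent hydroxyl. Ring H is thereby reduced to a one-step building block. The forward coupling must arylate a phenol flanked by two ortho oxygens without loss of the silyl group.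

**47 from 44, 44 from 41 plus 3, 41 from 40 plus 15.** The C1–C2 bond of ring G is cut (ring expansion in reverse), then the bond between the carbinol carbon of the four-membered ring and the vinyl carbon together with the O–Si bond, then the O–vinyl bond. Ring G falls apart into a squarate (C2–C5), a two-carbon unit (C1, C6) and the phenol oxygen of ring F. The forward steps demand a configurationally defined Z vinyllithium and outward rotation of the silyloxy group.

**40 from 38, 38 from 36 plus 25; 36 from 33, 33 from 30 plus 3, 30 from 29 plus 15.** Rings F and E are removed by the same operations. In addition the benzyl group on O5 of ring E is traced back to silicon, because the silyl ether is needed only to distinguish O2 from O5 during arylation. The demand is that the silyl-to-benzyl exchange precedes the next vinylation, since an aryl silyl ether would not survive its carbonate/DMF medium.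

**29 from 27, 27 from 23 plus 25.** Ring D is removed in the same way: C4–O back to C4–CHO, benzyl on O5 of ring C back to silicon, then the ether bond between O2 of ring C and C1 of ring D.

**23 from 20.** The C1–C2 bond of ring C is cut and the ring is contracted to a cyclobutenone; 20 and 23 are isomers, so no atom is lost or gained. This is the largest single gain in simplicity, because a benzene ring with five differentiated oxygens becomes a symmetrical squarate plus an enol ether. The forward step demands torquoselective ring opening.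

**20 from 17 plus 3, and 17 from 14 plus 15.** The C–C bond between the carbinol carbon and the vinyl group and the O–Si bond are cut, then the O–vinyl bond. This leaves a phenol, a C2 dihalide and a squarate. The forward step needs halogen–lithium exchange that is faster than loss of aryloxide from the vinyllithium, and silylation before the alkoxide is warmed.

**14 from 12, and 12 from 9 plus 11.** The C5–O bond of ring B is traced back to a formyl group, and the ether bond between ring A oxygen and C1 of ring B is cut. Both rings become simple benzaldehyde-derived monomers. The forward coupling uses a doubly ortho-substituted phenol and an unhindered bromide.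

**9 from 7, 7 from 6, 6 from 4; 11 from 10; 25 from 24 plus 2; 3 from 1 plus 2.** O–benzyl bonds, one C–CHO bond (ring A) and two aryl C–O bonds (ring D/F/H block) are cut back to catalogue compounds. The demands are selectivity for fluoride over bromide in the formation of 25 and two molecules of 2 for each molecule of 3 and of 25.

## Other disconnections considered

Alternative 1: The cut is made at seven aryl C–OH bonds, at C4 of ring A and at C3 and C4 of rings C, E and G, each traced back to an aryl–CHO bond. Forward, the heptaaldehyde A2 would be treated with mCPBA, seven aryl groups would migrate to oxygen (Baeyer–Villiger/Dakin), and methanolysis of the formates would give the heptaphenol A1, which hydrogenolysis would convert into 51.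
- In its favour: formyl groups are the classical activators for building diaryl ethers by nucleophilic aromatic substitution, so one substituent would serve for chain assembly and as latent hydroxyl. The oxidation is ionic, well understood and needs no cryogenic organometallic step. One operation would form seven C–O bonds, which is better in bonds per step than anything in the chosen plan.
- Against it here: the step forms no ring and no ether, so each pentasubstituted ring of A2 (three oxygens and two adjacent formyl groups) must be made beforehand and is no easier to obtain than the pentaoxygenated rings themselves. Ortho-diformyl arenes can divert through hydrates, lactols or hydride migration, and sevenfold fidelity is required.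
- Comparison: the mechanism is the equal of the chosen plan for an isolated electron-rich aldehyde (the plan uses it five times) and weaker for the three phthalaldehyde units. Structurally it postpones the differentiation of the five oxygens without solving it. In step count it wins at the last stage and loses in the preparation of A2.

Alternative 2: Ring A is cut at its C3–C4 bond and unravelled into a 3,5-dioxoheptanedioate chain that carries the rest of the molecule as a 4-aryloxy substituent. Forward, base would deprotonate the C6 methylene of the diketo diester A4, intramolecular Claisen (Dieckmann-type) acylation of the C1 ester would close the ring, and enolisation would give the phloroglucinol carboxylate A3. Saponification, decarboxylation and hydrogenolysis would then lead to 51.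
- In its favour: a biomimetic, polyketide-like aromatisation under mild ionic conditions, with unambiguous placement of the three hydroxyls. Ring A needs no protecting groups, a point on which it is better than the chosen plan.
- Against it: it constructs the one ring that is available from 4 in three steps and leaves rings C, E and G untouched. It places the attachment of the whole B–H aryloxy group to the central carbon of a tricarbonyl chain at the very end, and the free, highly nucleophilic ring A of A3 must then survive ester removal.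
- Comparison: mechanistically the condensation is at least as predictable as the pericyclic sequence and needs no torquoselectivity (equal or better). Structurally it contributes far less, since the difficulty does not lie in ring A. In steps it is worse, because the ester must be removed and everything else must still be made by other means.

Alternative 3: Ring E is cut at three bonds, C5–C6, C1–C2 and C4–C5, which divides the octamer into the ethynyl ether A7 of the A–D tetramer (C1 and C6 of ring E) and the cyclobutenone A6 that carries rings F–H on its aryloxy group (C2–C5 of ring E). Forward, heating A6 would open it to a vinylketene, [2+2] cycloaddition with the alkyne of A7 would give a 4-vinylcyclobutenone, and a second four-electron opening, six-electron closure and tautomerisation (Danheiser-type benzannulation) would give A5. The only free hydroxyl of A5 is one the target also has, so a single hydrogenolysis would finish 51.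
- In its favour: it is the most convergent plan, joining a tetramer and a trimer while creating a ring and three bonds, and the path from key product to target is shorter than in the chosen plan; both are points on which it is better. It uses the same mapping of four ring carbons onto a squarate, so structurally it is the equal of the chosen plan.
- Against it: A6 is an unsymmetrical cyclobutenone with an aryl vinylogous ester and an sp3 C–H carbon, whose preparation from a squarate needs a regioselective reduction and two differentiated O-substitutions. A7 is a heat-sensitive aryl ynol ether of a doubly ortho-substituted phenol. The cascade has four pericyclic events, one of them bimolecular, against two unimolecular ones in the chosen step.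
- Comparison: rings C and G would still have to be built, most plausibly by the chosen ring expansion, so this alternative complements the plan more than it replaces it.

Key step: step 10

**Remarks on the chemistry**

- Assumption: 1,2-dibromoethylene is used as the commercial cis/trans mixture (the cis isomer is the faster source of bromoacetylene); 5-bromo-2,3-dihydroxybenzaldehyde and 4-bromo-2,6-difluorobenzaldehyde are taken as catalogue compounds.
- Structure check: 20 and 23 are isomers and the numbering of ring C agrees with the target, so neither structure needs correction.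
- Precursor design: the tertiary alkoxide is silylated in the flask in which it forms, and the aryl silyl ether is exchanged for benzyl directly after the arylation in which it is needed.
- Stoichiometry: steps 1 and 11 each build two molecules of benzyl alcohol into the product.
- Bromoacetylene: it is numbered 16 where it first forms (step 8). In steps 14 and 19 the same transient reagent is made again from 15 in the presence of the phenoxide and used up at once.
- Safety: bromoacetylene is never isolated or stored. The vinylations run in a closed, argon-flushed vessel, and residual haloalkyne is destroyed with diethylamine before the vessel is opened.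
- Linear growth: the chain is grown from ring A to ring H because every ring expansion leaves the new ring as the phenolic partner; a preassembled right-hand block would have to carry an unactivated aryl halide through the organolithium steps.
- Names: rings keep the letters of the target. Ring B carries O–A at C1 and the oxygen towards ring C at C5. Rings D, F and H carry the oxygen to the preceding ring at C1 and the next oxygen (or formyl carbon) at C4. Rings C, E and G carry the oxygen to the preceding ring at C1, the oxygen towards the following ring at C2 and H at C6. "A–B aryloxy" is 2,3-bis(benzyloxy)-5-[2,4,6-tris(benzyloxy)phenoxy]phenoxy. "Perbenzylated" means every oxygen not mentioned is a benzyl ether; OBn = benzyloxy, OTBS = tert-butyldimethylsilyloxy.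

## Steps

Step 1
Reactants: 1 squaric acid; 2 benzyl alcohol
Product: 3 dibenzyl squarate (3,4-bis(benzyloxy)cyclobut-3-ene-1,2-dione)
Conditions: 2 (4 equiv), toluene, reflux, Dean–Stark removal of water
Reagents that add atoms: benzyl alcohol, OCc1ccccc1
Why: Fischer-type esterification of the strongly acidic vinylogous diacid, driven by removal of water; two molecules of benzyl alcohol are incorporated, which is the standard route to dialkyl squarates.

Step 2
Reactants: 4 phloroglucinol
Product: 6 2,4,6-trihydroxybenzaldehyde, via iminium chloride 5 (not isolated)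
Conditions: POCl3, DMF, EtOAc, 0 °C to rt; then H2O, 50 °C
Reagents that add atoms: N,N-dimethylformamide, CN(C)C=O; water, O
Why: Vilsmeier–Haack formylation; the iminium group deactivates the ring against a second attack and is hydrolysed to the aldehyde on aqueous work-up.

Step 3
Reactants: 6 2,4,6-trihydroxybenzaldehyde
Product: 7 2,4,6-tris(benzyloxy)benzaldehyde
Conditions: BnBr, K2CO3, DMF, 60 °C
Reagents that add atoms: benzyl bromide, BrCc1ccccc1
Why: Williamson etherification; the formyl group lowers the C-nucleophilicity of the phloroglucinol nucleus, so O-benzylation of all three phenols should dominate.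

Step 4
Reactants: 7 2,4,6-tris(benzyloxy)benzaldehyde
Product: 9 2,4,6-tris(benzyloxy)phenol, via aryl formate 8 (not isolated)
Conditions: mCPBA (1.2 equiv), CH2Cl2, 0 °C to rt; then K2CO3 (cat.), MeOH, 0 °C
Reagents that add atoms: mCPBA, OOC(=O)c1cccc(Cl)c1
Why: Dakin-type Baeyer–Villiger oxidation; the trialkoxyphenyl group migrates in preference to hydrogen, and the aryl formate is cleaved by methanolysis.

Step 5
Reactants: 10 5-bromo-2,3-dihydroxybenzaldehyde
Product: 11 2,3-bis(benzyloxy)-5-bromobenzaldehyde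
Conditions: BnBr, K2CO3, DMF, 50 °C
Reagents that add atoms: benzyl bromide, BrCc1ccccc1
Why: Williamson etherification of both phenols; bromide and aldehyde are inert.

Step 6
Reactants: 9 2,4,6-tris(benzyloxy)phenol; 11 2,3-bis(benzyloxy)-5-bromobenzaldehyde
Product: 12 dimer A–B aldehyde (2,3-bis(benzyloxy)-5-[2,4,6-tris(benzyloxy)phenoxy]benzaldehyde)
Conditions: CuI (10 mol %), picolinic acid (20 mol %), K3PO4, DMSO, 90 °C, argon
Reagents that add atoms: none
Why: Ullmann-type C–O coupling under monovalent copper/picolinate catalysis, a system suited to doubly ortho-substituted phenols; the bromide has no ortho substituent and the non-enolisable aldehyde tolerates K3PO4.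

Step 7
Reactants: 12 dimer A–B aldehyde
Product: 14 dimer A–B phenol (2,3-bis(benzyloxy)-5-[2,4,6-tris(benzyloxy)phenoxy]phenol), via aryl formate 13 (not isolated)
Conditions: mCPBA (1.2 equiv), CH2Cl2, 0 °C to rt; then K2CO3 (cat.), MeOH, 0 °C, argon
Reagents that add atoms: mCPBA, OOC(=O)c1cccc(Cl)c1
Why: Dakin-type Baeyer–Villiger oxidation; the ortho benzyloxy group makes the aryl ring the migrating group, and methanolysis frees the C5 phenol of ring B.

Step 8
Reactants: 14 dimer A–B phenol; 15 1,2-dibromoethylene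
Product: 17 (Z)-2-bromovinyl ether of the dimer (ring B C5–O–CH=CHBr), via bromoacetylene 16 (not isolated)
Conditions: 15 (3 equiv), Cs2CO3, DMF, 60 °C, closed vessel, argon; then Et2NH quench
Reagents that add atoms: none
Why: Nucleophilic vinylic substitution by elimination–addition: base converts 15 into bromoacetylene 16, and anti addition of the phenoxide places oxygen and bromine cis, which sets the Z geometry. Excess 15 suppresses a second addition.

Step 9
Reactants: 17 (Z)-2-bromovinyl ether of the dimer; 3 dibenzyl squarate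
Product: 20 racemic 2,3-bis(benzyloxy)-4-(tert-butyldimethylsilyloxy)-4-[(Z)-2-(A–B aryloxy)vinyl]cyclobut-2-enone, via vinyllithium 18 (not isolated), via lithium alkoxide 19 (not isolated)
Conditions: t-BuLi (2.0 equiv), THF–Et2O, −78 °C; added to 3 (1.5 equiv), THF, −78 °C; then TBSOTf, 2,6-lutidine, −78 to −20 °C
Reagents that add atoms: tert-butyldimethylsilyl trifluoromethanesulfonate, CC(C)(C)[Si](C)(C)OS(=O)(=O)C(F)(F)F
Why: Bromine–lithium exchange with retention gives the chelated Z vinyllithium, which adds 1,2 to one squarate carbonyl (standard squarate addition); O-silylation of the tertiary alkoxide before warming prevents anion-accelerated ring opening. The new C4 stereocentre forms as a racemate and is destroyed in step 10.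

Step 10
Reactants: 20 racemic 4-silyloxy-4-[(Z)-2-(A–B aryloxy)vinyl]cyclobutenone
Product: 23 trimer A–C phenol (ring C: 2-OH; 3,4-OBn; 5-OTBS), via dienylketene 21 (not isolated), via cyclohexadienone 22 (not isolated)
Conditions: toluene (degassed), 110 °C
Reagents that add atoms: none
Why: Moore rearrangement: heating opens the C1–C4 bond of the cyclobutenone in a conrotatory four-electron electrocyclic reaction and gives dienylketene 21. The step needs torquoselectivity, which the substrate secures because the silyloxy donor on C4 rotates outward and so turns the aryloxyvinyl group inward, cis to the ketene. Disrotatory six-electron electrocyclisation joins the ketene carbon to the aryloxy-bearing vinyl carbon, that is, forms the C1–C2 bond of ring C, and closes the six-membered ring as cyclohexadienone 22. Tautomerisation moves the C1 hydrogen to the carbonyl oxygen and aromatises the ring. C2–OH is then the only free phenol, because O5 carries silicon and O3/O4 carry benzyl. The closest known reaction type is the thermal ring expansion of squarate-derived 4-alkenyl- and 4-aryl-4-oxycyclobutenones to hydroquinone monoethers. No stereocentre results, since the C4 centre of 20 is lost on ring opening and the C1 centre of 22 on aromatisation. Regiochemistry follows from connectivity alone, since the ketene carbon can reach only the terminal vinyl carbon, and degassed solvent protects the electron-rich phenol from oxidation.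

Step 11
Reactants: 24 4-bromo-2,6-difluorobenzaldehyde; 2 benzyl alcohol
Product: 25 2,6-bis(benzyloxy)-4-bromobenzaldehyde
Conditions: 2 (2.3 equiv), NaH (2.2 equiv), THF, 0 °C; then 24, 0 °C to rt, then 40 °C
Reagents that add atoms: benzyl alcohol, OCc1ccccc1
Why: Twofold nucleophilic aromatic substitution by sodium benzyloxide, which builds in two molecules of benzyl alcohol; both fluorides are ortho to the formyl group and fluoride is by far the better leaving group in addition–elimination, so the bromide should stay.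

Step 12
Reactants: 23 trimer A–C phenol; 25 2,6-bis(benzyloxy)-4-bromobenzaldehyde
Product: 27 perbenzylated tetramer A–D aldehyde (ring D: 4-CHO), via silyl ether aldehyde 26 (not isolated)
Conditions: Pd2(dba)3 (2.5 mol %), tBuXPhos (6 mol %), K3PO4, toluene, 100 °C; then DMF, CsF, BnBr, rt
Reagents that add atoms: benzyl bromide, BrCc1ccccc1
Why: Buchwald–Hartwig-type C–O coupling: zerovalent palladium inserts into the C–Br bond para to the formyl group, and the electron-poor aryl favours C–O reductive elimination. The heterogeneous, aprotic medium should spare the silyl ether until fluoride removes it and the phenoxide is benzylated in the same flask (desilylative Williamson etherification).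

Step 13
Reactants: 27 perbenzylated tetramer A–D aldehyde
Product: 29 tetramer A–D phenol (ring D: 4-OH), via aryl formate 28 (not isolated)
Conditions: mCPBA (1.2 equiv), CH2Cl2, 0 °C to rt; then K2CO3 (cat.), MeOH, 0 °C, argon
Reagents that add atoms: mCPBA, OOC(=O)c1cccc(Cl)c1
Why: Dakin-type Baeyer–Villiger oxidation; the 2,6-dialkoxy-4-aryloxyphenyl group migrates readily and methanolysis frees the C4 phenol of ring D.

Step 14
Reactants: 29 tetramer A–D phenol; 15 1,2-dibromoethylene
Product: 30 (Z)-2-bromovinyl ether of the tetramer (ring D C4–O–CH=CHBr)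
Conditions: 15 (3 equiv), Cs2CO3, DMF, 60 °C, closed vessel, argon; then Et2NH quench
Reagents that add atoms: none
Why: Elimination–addition vinylation as in step 8, with bromoacetylene again made from 15 in the flask and consumed at once; the small linear electrophile should be reached even by the doubly ortho-substituted phenoxide, anti addition sets the Z geometry, and only benzyl ethers are exposed to the base.

Step 15
Reactants: 30 (Z)-2-bromovinyl ether of the tetramer; 3 dibenzyl squarate
Product: 33 racemic 2,3-bis(benzyloxy)-4-(tert-butyldimethylsilyloxy)-4-[(Z)-2-(tetramer A–D aryloxy)vinyl]cyclobut-2-enone, via vinyllithium 31 (not isolated), via lithium alkoxide 32 (not isolated)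
Conditions: t-BuLi (2.0 equiv), THF–Et2O, −78 °C; added to 3 (1.5 equiv), THF, −78 °C; then TBSOTf, 2,6-lutidine, −78 to −20 °C
Reagents that add atoms: tert-butyldimethylsilyl trifluoromethanesulfonate, CC(C)(C)[Si](C)(C)OS(=O)(=O)C(F)(F)F
Why: Bromine–lithium exchange, 1,2-addition to the squarate and silylation in the flask, as in step 9; the racemic C4 centre is lost in step 16.

Step 16
Reactants: 33 racemic 4-silyloxy-4-[(Z)-2-(tetramer A–D aryloxy)vinyl]cyclobutenone
Product: 36 pentamer A–E phenol (ring E: 2-OH; 3,4-OBn; 5-OTBS), via dienylketene 34 (not isolated), via cyclohexadienone 35 (not isolated)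
Conditions: toluene (degassed), 110 °C
Reagents that add atoms: none
Why: Moore rearrangement as in step 10: outward rotation of the silyloxy group, six-electron closure forming the C1–C2 bond of ring E, and tautomerisation; no stereocentre remains.

Step 17
Reactants: 36 pentamer A–E phenol; 25 2,6-bis(benzyloxy)-4-bromobenzaldehyde
Product: 38 perbenzylated hexamer A–F aldehyde (ring F: 4-CHO), via silyl ether aldehyde 37 (not isolated)
Conditions: Pd2(dba)3 (2.5 mol %), tBuXPhos (6 mol %), K3PO4, toluene, 100 °C; then DMF, CsF, BnBr, rt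
Reagents that add atoms: benzyl bromide, BrCc1ccccc1
Why: Buchwald–Hartwig-type C–O coupling followed by desilylative benzylation, as in step 12.

Step 18
Reactants: 38 perbenzylated hexamer A–F aldehyde
Product: 40 hexamer A–F phenol (ring F: 4-OH), via aryl formate 39 (not isolated)
Conditions: mCPBA (1.2 equiv), CH2Cl2, 0 °C to rt; then K2CO3 (cat.), MeOH, 0 °C, argon
Reagents that add atoms: mCPBA, OOC(=O)c1cccc(Cl)c1
Why: Dakin-type Baeyer–Villiger oxidation as in step 13.

Step 19
Reactants: 40 hexamer A–F phenol; 15 1,2-dibromoethylene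
Product: 41 (Z)-2-bromovinyl ether of the hexamer (ring F C4–O–CH=CHBr)
Conditions: 15 (3 equiv), Cs2CO3, DMF, 60 °C, closed vessel, argon; then Et2NH quench
Reagents that add atoms: none
Why: Elimination–addition vinylation as in steps 8 and 14, with bromoacetylene again made from 15 in the flask and consumed at once; anti addition of the phenoxide sets the Z geometry.

Step 20
Reactants: 41 (Z)-2-bromovinyl ether of the hexamer; 3 dibenzyl squarate
Product: 44 racemic 2,3-bis(benzyloxy)-4-(tert-butyldimethylsilyloxy)-4-[(Z)-2-(hexamer A–F aryloxy)vinyl]cyclobut-2-enone, via vinyllithium 42 (not isolated), via lithium alkoxide 43 (not isolated)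
Conditions: t-BuLi (2.0 equiv), THF–Et2O, −78 °C; added to 3 (1.5 equiv), THF, −78 °C; then TBSOTf, 2,6-lutidine, −78 to −20 °C
Reagents that add atoms: tert-butyldimethylsilyl trifluoromethanesulfonate, CC(C)(C)[Si](C)(C)OS(=O)(=O)C(F)(F)F
Why: Bromine–lithium exchange, squarate 1,2-addition and silylation in the flask, as in step 9; the racemic C4 centre is lost in step 21.

Step 21
Reactants: 44 racemic 4-silyloxy-4-[(Z)-2-(hexamer A–F aryloxy)vinyl]cyclobutenone
Product: 47 heptamer A–G phenol (ring G: 2-OH; 3,4-OBn; 5-OTBS), via dienylketene 45 (not isolated), via cyclohexadienone 46 (not isolated)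
Conditions: toluene (degassed), 110 °C
Reagents that add atoms: none
Why: Moore rearrangement as in step 10, forming the C1–C2 bond of ring G; torquoselectivity again rests on the silyloxy donor.

Step 22
Reactants: 47 heptamer A–G phenol; 25 2,6-bis(benzyloxy)-4-bromobenzaldehyde
Product: 48 octamer A–H aldehyde (ring H: 4-CHO; ring G: 5-OTBS)
Conditions: Pd2(dba)3 (2.5 mol %), tBuXPhos (6 mol %), K3PO4, toluene, 100 °C
Reagents that add atoms: none
Why: Buchwald–Hartwig-type C–O coupling as in step 12; the silyl ether is kept because the next step removes it.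

Step 23
Reactants: 48 octamer A–H aldehyde
Product: 50 octamer diphenol (ring H: 4-OH; ring G: 5-OH; nineteen OBn), via aryl formate 49 (not isolated)
Conditions: mCPBA (1.2 equiv), NaHCO3, CH2Cl2, 0 °C to rt; then K2CO3, MeOH–THF, rt, argon
Reagents that add atoms: mCPBA, OOC(=O)c1cccc(Cl)c1
Why: Dakin-type Baeyer–Villiger oxidation of the ring H aldehyde; K2CO3 in methanol then cleaves the aryl formate and, by methanolysis at silicon, the aryl silyl ether, so that only benzyl ethers remain.

Step 24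
Reactants: 50 octamer diphenol
Product: 51 target octamer (CNP0175816.0)
Conditions: H2 (1 atm), Pd(OH)2/C, THF–MeOH, rt; filtration and concentration under argon
Reagents that add atoms: none
Why: Catalytic hydrogenolysis of the nineteen aryl benzyl ethers under neutral conditions; diaryl ethers and the arene rings should not be reduced at this pressure, and the absence of base protects the polyphenol from oxidation.

## Compound list

1 | squaric acid | OC1=C(O)C(=O)C1=O | starting material
2 | benzyl alcohol | OCc1ccccc1 | starting material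
3 | dibenzyl squarate | O=C1C(=O)C(OCc9ccccc9)=C1OCc9ccccc9 | intermediate
4 | phloroglucinol | Oc1cc(O)cc(O)c1 | starting material
5 | N,N-dimethyl(2,4,6-trihydroxybenzylidene)iminium chloride | C[N+](C)=Cc1c(O)cc(O)cc1O.[Cl-] | intermediate
6 | 2,4,6-trihydroxybenzaldehyde | O=Cc1c(O)cc(O)cc1O | intermediate
7 | 2,4,6-tris(benzyloxy)benzaldehyde | O=Cc1c(OCc9ccccc9)cc(OCc9ccccc9)cc1OCc9ccccc9 | intermediate
8 | 2,4,6-tris(benzyloxy)phenyl formate | O=COc1c(OCc9ccccc9)cc(OCc9ccccc9)cc1OCc9ccccc9 | intermediate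
9 | 2,4,6-tris(benzyloxy)phenol (ring A) | Oc1c(OCc9ccccc9)cc(OCc9ccccc9)cc1OCc9ccccc9 | intermediate
10 | 5-bromo-2,3-dihydroxybenzaldehyde | O=Cc1cc(Br)cc(O)c1O | starting material
11 | 2,3-bis(benzyloxy)-5-bromobenzaldehyde | O=Cc1cc(Br)cc(OCc9ccccc9)c1OCc9ccccc9 | intermediate
12 | dimer A–B aldehyde, 2,3-bis(benzyloxy)-5-[2,4,6-tris(benzyloxy)phenoxy]benzaldehyde | O=Cc3cc(Oc4c(OCc9ccccc9)cc(OCc9ccccc9)cc4OCc9ccccc9)cc(OCc9ccccc9)c3OCc9ccccc9 | intermediate
13 | dimer A–B formate, 2,3-bis(benzyloxy)-5-[2,4,6-tris(benzyloxy)phenoxy]phenyl formate | O=COc3cc(Oc4c(OCc9ccccc9)cc(OCc9ccccc9)cc4OCc9ccccc9)cc(OCc9ccccc9)c3OCc9ccccc9 | intermediate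
14 | dimer A–B phenol, 2,3-bis(benzyloxy)-5-[2,4,6-tris(benzyloxy)phenoxy]phenol | Oc3cc(Oc4c(OCc9ccccc9)cc(OCc9ccccc9)cc4OCc9ccccc9)cc(OCc9ccccc9)c3OCc9ccccc9 | intermediate
15 | 1,2-dibromoethylene (commercial cis/trans mixture) | BrC=CBr | starting material
16 | bromoacetylene | BrC#C | intermediate
17 | (Z)-2-bromovinyl ether of 14, 1,2-bis(benzyloxy)-3-[(Z)-2-bromovinyloxy]-5-[2,4,6-tris(benzyloxy)phenoxy]benzene | Br/C=C\Oc3cc(Oc4c(OCc9ccccc9)cc(OCc9ccccc9)cc4OCc9ccccc9)cc(OCc9ccccc9)c3OCc9ccccc9 | intermediate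
18 | (Z)-2-(A–B aryloxy)vinyllithium | [Li]/C=C\Oc3cc(Oc4c(OCc9ccccc9)cc(OCc9ccccc9)cc4OCc9ccccc9)cc(OCc9ccccc9)c3OCc9ccccc9 | intermediate
19 | racemic lithium 2,3-bis(benzyloxy)-4-oxo-1-[(Z)-2-(A–B aryloxy)vinyl]cyclobut-2-en-1-olate | O=C1C(OCc9ccccc9)=C(OCc9ccccc9)C1(O[Li])/C=C\Oc3cc(Oc4c(OCc9ccccc9)cc(OCc9ccccc9)cc4OCc9ccccc9)cc(OCc9ccccc9)c3OCc9ccccc9 | intermediate
20 | racemic 2,3-bis(benzyloxy)-4-(tert-butyldimethylsilyloxy)-4-[(Z)-2-(A–B aryloxy)vinyl]cyclobut-2-enone | O=C1C(OCc9ccccc9)=C(OCc9ccccc9)C1(O[Si](C)(C)C(C)(C)C)/C=C\Oc2cc(Oc3c(OCc9ccccc9)cc(OCc9ccccc9)cc3OCc9ccccc9)cc(OCc9ccccc9)c2OCc9ccccc9 | intermediate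
21 | dienylketene, (3Z,5Z)-2,3-bis(benzyloxy)-4-(tert-butyldimethylsilyloxy)-6-(A–B aryloxy)hexa-1,3,5-trien-1-one | O=C=C(OCc9ccccc9)/C(OCc9ccccc9)=C(\C=C/Oc3cc(Oc4c(OCc9ccccc9)cc(OCc9ccccc9)cc4OCc9ccccc9)cc(OCc9ccccc9)c3OCc9ccccc9)O[Si](C)(C)C(C)(C)C | intermediate
22 | racemic 6-(A–B aryloxy)-2,3-bis(benzyloxy)-4-(tert-butyldimethylsilyloxy)cyclohexa-2,4-dien-1-one | O=C1C(OCc9ccccc9)=C(OCc9ccccc9)C(O[Si](C)(C)C(C)(C)C)=CC1Oc3cc(Oc4c(OCc9ccccc9)cc(OCc9ccccc9)cc4OCc9ccccc9)cc(OCc9ccccc9)c3OCc9ccccc9 | intermediate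
23 | trimer A–C phenol (ring C: 2-OH, 3,4-OBn, 5-OTBS; rings A and B perbenzylated) | Oc1c(OCc9ccccc9)c(OCc9ccccc9)c(O[Si](C)(C)C(C)(C)C)cc1Oc2cc(Oc3c(OCc9ccccc9)cc(OCc9ccccc9)cc3OCc9ccccc9)cc(OCc9ccccc9)c2OCc9ccccc9 | intermediate
24 | 4-bromo-2,6-difluorobenzaldehyde | O=Cc1c(F)cc(Br)cc1F | starting material
25 | 2,6-bis(benzyloxy)-4-bromobenzaldehyde | O=Cc1c(OCc9ccccc9)cc(Br)cc1OCc9ccccc9 | intermediate
26 | tetramer A–D aldehyde silyl ether (ring D: 4-CHO, 3,5-OBn; ring C: 3,4-OBn, 5-OTBS) | O=Cc1c(OCc9ccccc9)cc(Oc2c(OCc9ccccc9)c(OCc9ccccc9)c(O[Si](C)(C)C(C)(C)C)cc2Oc3cc(Oc4c(OCc9ccccc9)cc(OCc9ccccc9)cc4OCc9ccccc9)cc(OCc9ccccc9)c3OCc9ccccc9)cc1OCc9ccccc9 | intermediate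
27 | perbenzylated tetramer A–D aldehyde (ring D: 4-CHO) | O=Cc1c(OCc9ccccc9)cc(Oc2c(OCc9ccccc9)c(OCc9ccccc9)c(OCc9ccccc9)cc2Oc3cc(Oc4c(OCc9ccccc9)cc(OCc9ccccc9)cc4OCc9ccccc9)cc(OCc9ccccc9)c3OCc9ccccc9)cc1OCc9ccccc9 | intermediate
28 | perbenzylated tetramer A–D formate (ring D: 4-OCHO) | O=COc1c(OCc9ccccc9)cc(Oc2c(OCc9ccccc9)c(OCc9ccccc9)c(OCc9ccccc9)cc2Oc3cc(Oc4c(OCc9ccccc9)cc(OCc9ccccc9)cc4OCc9ccccc9)cc(OCc9ccccc9)c3OCc9ccccc9)cc1OCc9ccccc9 | intermediate
29 | tetramer A–D phenol (ring D: 4-OH, 3,5-OBn; rings A–C perbenzylated) | Oc1c(OCc9ccccc9)cc(Oc2c(OCc9ccccc9)c(OCc9ccccc9)c(OCc9ccccc9)cc2Oc3cc(Oc4c(OCc9ccccc9)cc(OCc9ccccc9)cc4OCc9ccccc9)cc(OCc9ccccc9)c3OCc9ccccc9)cc1OCc9ccccc9 | intermediate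
30 | (Z)-2-bromovinyl ether of 29 (ring D C4–O–CH=CHBr) | Br/C=C\Oc1c(OCc9ccccc9)cc(Oc2c(OCc9ccccc9)c(OCc9ccccc9)c(OCc9ccccc9)cc2Oc3cc(Oc4c(OCc9ccccc9)cc(OCc9ccccc9)cc4OCc9ccccc9)cc(OCc9ccccc9)c3OCc9ccccc9)cc1OCc9ccccc9 | intermediate
31 | (Z)-2-(tetramer A–D aryloxy)vinyllithium | [Li]/C=C\Oc1c(OCc9ccccc9)cc(Oc2c(OCc9ccccc9)c(OCc9ccccc9)c(OCc9ccccc9)cc2Oc3cc(Oc4c(OCc9ccccc9)cc(OCc9ccccc9)cc4OCc9ccccc9)cc(OCc9ccccc9)c3OCc9ccccc9)cc1OCc9ccccc9 | intermediate
32 | racemic lithium alkoxide of the 4-hydroxy-4-[(Z)-2-(tetramer A–D aryloxy)vinyl]-2,3-bis(benzyloxy)cyclobutenone | O=C5C(OCc9ccccc9)=C(OCc9ccccc9)C5(O[Li])/C=C\Oc1c(OCc9ccccc9)cc(Oc2c(OCc9ccccc9)c(OCc9ccccc9)c(OCc9ccccc9)cc2Oc3cc(Oc4c(OCc9ccccc9)cc(OCc9ccccc9)cc4OCc9ccccc9)cc(OCc9ccccc9)c3OCc9ccccc9)cc1OCc9ccccc9 | intermediate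
33 | racemic 2,3-bis(benzyloxy)-4-(tert-butyldimethylsilyloxy)-4-[(Z)-2-(tetramer A–D aryloxy)vinyl]cyclobut-2-enone | O=C5C(OCc9ccccc9)=C(OCc9ccccc9)C5(O[Si](C)(C)C(C)(C)C)/C=C\Oc1c(OCc9ccccc9)cc(Oc2c(OCc9ccccc9)c(OCc9ccccc9)c(OCc9ccccc9)cc2Oc3cc(Oc4c(OCc9ccccc9)cc(OCc9ccccc9)cc4OCc9ccccc9)cc(OCc9ccccc9)c3OCc9ccccc9)cc1OCc9ccccc9 | intermediate
34 | dienylketene for ring E, (3Z,5Z)-2,3-bis(benzyloxy)-4-(tert-butyldimethylsilyloxy)-6-(tetramer A–D aryloxy)hexa-1,3,5-trien-1-one | O=C=C(OCc9ccccc9)/C(OCc9ccccc9)=C(\C=C/Oc1c(OCc9ccccc9)cc(Oc2c(OCc9ccccc9)c(OCc9ccccc9)c(OCc9ccccc9)cc2Oc3cc(Oc4c(OCc9ccccc9)cc(OCc9ccccc9)cc4OCc9ccccc9)cc(OCc9ccccc9)c3OCc9ccccc9)cc1OCc9ccccc9)O[Si](C)(C)C(C)(C)C | intermediate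
35 | racemic 6-(tetramer A–D aryloxy)-2,3-bis(benzyloxy)-4-(tert-butyldimethylsilyloxy)cyclohexa-2,4-dien-1-one | O=C5C(OCc9ccccc9)=C(OCc9ccccc9)C(O[Si](C)(C)C(C)(C)C)=CC5Oc1c(OCc9ccccc9)cc(Oc2c(OCc9ccccc9)c(OCc9ccccc9)c(OCc9ccccc9)cc2Oc3cc(Oc4c(OCc9ccccc9)cc(OCc9ccccc9)cc4OCc9ccccc9)cc(OCc9ccccc9)c3OCc9ccccc9)cc1OCc9ccccc9 | intermediate
36 | pentamer A–E phenol (ring E: 2-OH, 3,4-OBn, 5-OTBS; rings A–D perbenzylated) | Oc5c(OCc9ccccc9)c(OCc9ccccc9)c(O[Si](C)(C)C(C)(C)C)cc5Oc1c(OCc9ccccc9)cc(Oc2c(OCc9ccccc9)c(OCc9ccccc9)c(OCc9ccccc9)cc2Oc3cc(Oc4c(OCc9ccccc9)cc(OCc9ccccc9)cc4OCc9ccccc9)cc(OCc9ccccc9)c3OCc9ccccc9)cc1OCc9ccccc9 | intermediate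
37 | hexamer A–F aldehyde silyl ether (ring F: 4-CHO, 3,5-OBn; ring E: 3,4-OBn, 5-OTBS) | O=Cc6c(OCc9ccccc9)cc(Oc5c(OCc9ccccc9)c(OCc9ccccc9)c(O[Si](C)(C)C(C)(C)C)cc5Oc1c(OCc9ccccc9)cc(Oc2c(OCc9ccccc9)c(OCc9ccccc9)c(OCc9ccccc9)cc2Oc3cc(Oc4c(OCc9ccccc9)cc(OCc9ccccc9)cc4OCc9ccccc9)cc(OCc9ccccc9)c3OCc9ccccc9)cc1OCc9ccccc9)cc6OCc9ccccc9 | intermediate
38 | perbenzylated hexamer A–F aldehyde (ring F: 4-CHO) | O=Cc6c(OCc9ccccc9)cc(Oc5c(OCc9ccccc9)c(OCc9ccccc9)c(OCc9ccccc9)cc5Oc1c(OCc9ccccc9)cc(Oc2c(OCc9ccccc9)c(OCc9ccccc9)c(OCc9ccccc9)cc2Oc3cc(Oc4c(OCc9ccccc9)cc(OCc9ccccc9)cc4OCc9ccccc9)cc(OCc9ccccc9)c3OCc9ccccc9)cc1OCc9ccccc9)cc6OCc9ccccc9 | intermediate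
39 | perbenzylated hexamer A–F formate (ring F: 4-OCHO) | O=COc6c(OCc9ccccc9)cc(Oc5c(OCc9ccccc9)c(OCc9ccccc9)c(OCc9ccccc9)cc5Oc1c(OCc9ccccc9)cc(Oc2c(OCc9ccccc9)c(OCc9ccccc9)c(OCc9ccccc9)cc2Oc3cc(Oc4c(OCc9ccccc9)cc(OCc9ccccc9)cc4OCc9ccccc9)cc(OCc9ccccc9)c3OCc9ccccc9)cc1OCc9ccccc9)cc6OCc9ccccc9 | intermediate
40 | hexamer A–F phenol (ring F: 4-OH, 3,5-OBn; rings A–E perbenzylated) | Oc6c(OCc9ccccc9)cc(Oc5c(OCc9ccccc9)c(OCc9ccccc9)c(OCc9ccccc9)cc5Oc1c(OCc9ccccc9)cc(Oc2c(OCc9ccccc9)c(OCc9ccccc9)c(OCc9ccccc9)cc2Oc3cc(Oc4c(OCc9ccccc9)cc(OCc9ccccc9)cc4OCc9ccccc9)cc(OCc9ccccc9)c3OCc9ccccc9)cc1OCc9ccccc9)cc6OCc9ccccc9 | intermediate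
41 | (Z)-2-bromovinyl ether of 40 (ring F C4–O–CH=CHBr) | Br/C=C\Oc6c(OCc9ccccc9)cc(Oc5c(OCc9ccccc9)c(OCc9ccccc9)c(OCc9ccccc9)cc5Oc1c(OCc9ccccc9)cc(Oc2c(OCc9ccccc9)c(OCc9ccccc9)c(OCc9ccccc9)cc2Oc3cc(Oc4c(OCc9ccccc9)cc(OCc9ccccc9)cc4OCc9ccccc9)cc(OCc9ccccc9)c3OCc9ccccc9)cc1OCc9ccccc9)cc6OCc9ccccc9 | intermediate
42 | (Z)-2-(hexamer A–F aryloxy)vinyllithium | [Li]/C=C\Oc6c(OCc9ccccc9)cc(Oc5c(OCc9ccccc9)c(OCc9ccccc9)c(OCc9ccccc9)cc5Oc1c(OCc9ccccc9)cc(Oc2c(OCc9ccccc9)c(OCc9ccccc9)c(OCc9ccccc9)cc2Oc3cc(Oc4c(OCc9ccccc9)cc(OCc9ccccc9)cc4OCc9ccccc9)cc(OCc9ccccc9)c3OCc9ccccc9)cc1OCc9ccccc9)cc6OCc9ccccc9 | intermediate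
43 | racemic lithium alkoxide of the 4-hydroxy-4-[(Z)-2-(hexamer A–F aryloxy)vinyl]-2,3-bis(benzyloxy)cyclobutenone | O=C7C(OCc9ccccc9)=C(OCc9ccccc9)C7(O[Li])/C=C\Oc6c(OCc9ccccc9)cc(Oc5c(OCc9ccccc9)c(OCc9ccccc9)c(OCc9ccccc9)cc5Oc1c(OCc9ccccc9)cc(Oc2c(OCc9ccccc9)c(OCc9ccccc9)c(OCc9ccccc9)cc2Oc3cc(Oc4c(OCc9ccccc9)cc(OCc9ccccc9)cc4OCc9ccccc9)cc(OCc9ccccc9)c3OCc9ccccc9)cc1OCc9ccccc9)cc6OCc9ccccc9 | intermediate
44 | racemic 2,3-bis(benzyloxy)-4-(tert-butyldimethylsilyloxy)-4-[(Z)-2-(hexamer A–F aryloxy)vinyl]cyclobut-2-enone | O=C7C(OCc9ccccc9)=C(OCc9ccccc9)C7(O[Si](C)(C)C(C)(C)C)/C=C\Oc6c(OCc9ccccc9)cc(Oc5c(OCc9ccccc9)c(OCc9ccccc9)c(OCc9ccccc9)cc5Oc1c(OCc9ccccc9)cc(Oc2c(OCc9ccccc9)c(OCc9ccccc9)c(OCc9ccccc9)cc2Oc3cc(Oc4c(OCc9ccccc9)cc(OCc9ccccc9)cc4OCc9ccccc9)cc(OCc9ccccc9)c3OCc9ccccc9)cc1OCc9ccccc9)cc6OCc9ccccc9 | intermediate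
45 | dienylketene for ring G, (3Z,5Z)-2,3-bis(benzyloxy)-4-(tert-butyldimethylsilyloxy)-6-(hexamer A–F aryloxy)hexa-1,3,5-trien-1-one | O=C=C(OCc9ccccc9)/C(OCc9ccccc9)=C(\C=C/Oc6c(OCc9ccccc9)cc(Oc5c(OCc9ccccc9)c(OCc9ccccc9)c(OCc9ccccc9)cc5Oc1c(OCc9ccccc9)cc(Oc2c(OCc9ccccc9)c(OCc9ccccc9)c(OCc9ccccc9)cc2Oc3cc(Oc4c(OCc9ccccc9)cc(OCc9ccccc9)cc4OCc9ccccc9)cc(OCc9ccccc9)c3OCc9ccccc9)cc1OCc9ccccc9)cc6OCc9ccccc9)O[Si](C)(C)C(C)(C)C | intermediate
46 | racemic 6-(hexamer A–F aryloxy)-2,3-bis(benzyloxy)-4-(tert-butyldimethylsilyloxy)cyclohexa-2,4-dien-1-one | O=C7C(OCc9ccccc9)=C(OCc9ccccc9)C(O[Si](C)(C)C(C)(C)C)=CC7Oc6c(OCc9ccccc9)cc(Oc5c(OCc9ccccc9)c(OCc9ccccc9)c(OCc9ccccc9)cc5Oc1c(OCc9ccccc9)cc(Oc2c(OCc9ccccc9)c(OCc9ccccc9)c(OCc9ccccc9)cc2Oc3cc(Oc4c(OCc9ccccc9)cc(OCc9ccccc9)cc4OCc9ccccc9)cc(OCc9ccccc9)c3OCc9ccccc9)cc1OCc9ccccc9)cc6OCc9ccccc9 | intermediate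
47 | heptamer A–G phenol (ring G: 2-OH, 3,4-OBn, 5-OTBS; rings A–F perbenzylated) | Oc7c(OCc9ccccc9)c(OCc9ccccc9)c(O[Si](C)(C)C(C)(C)C)cc7Oc6c(OCc9ccccc9)cc(Oc5c(OCc9ccccc9)c(OCc9ccccc9)c(OCc9ccccc9)cc5Oc1c(OCc9ccccc9)cc(Oc2c(OCc9ccccc9)c(OCc9ccccc9)c(OCc9ccccc9)cc2Oc3cc(Oc4c(OCc9ccccc9)cc(OCc9ccccc9)cc4OCc9ccccc9)cc(OCc9ccccc9)c3OCc9ccccc9)cc1OCc9ccccc9)cc6OCc9ccccc9 | intermediate
48 | octamer A–H aldehyde (ring H: 4-CHO, 3,5-OBn; ring G: 3,4-OBn, 5-OTBS; rings A–F perbenzylated) | O=Cc8c(OCc9ccccc9)cc(Oc7c(OCc9ccccc9)c(OCc9ccccc9)c(O[Si](C)(C)C(C)(C)C)cc7Oc6c(OCc9ccccc9)cc(Oc5c(OCc9ccccc9)c(OCc9ccccc9)c(OCc9ccccc9)cc5Oc1c(OCc9ccccc9)cc(Oc2c(OCc9ccccc9)c(OCc9ccccc9)c(OCc9ccccc9)cc2Oc3cc(Oc4c(OCc9ccccc9)cc(OCc9ccccc9)cc4OCc9ccccc9)cc(OCc9ccccc9)c3OCc9ccccc9)cc1OCc9ccccc9)cc6OCc9ccccc9)cc8OCc9ccccc9 | intermediate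
49 | octamer A–H formate (ring H: 4-OCHO; ring G: 5-OTBS) | O=COc8c(OCc9ccccc9)cc(Oc7c(OCc9ccccc9)c(OCc9ccccc9)c(O[Si](C)(C)C(C)(C)C)cc7Oc6c(OCc9ccccc9)cc(Oc5c(OCc9ccccc9)c(OCc9ccccc9)c(OCc9ccccc9)cc5Oc1c(OCc9ccccc9)cc(Oc2c(OCc9ccccc9)c(OCc9ccccc9)c(OCc9ccccc9)cc2Oc3cc(Oc4c(OCc9ccccc9)cc(OCc9ccccc9)cc4OCc9ccccc9)cc(OCc9ccccc9)c3OCc9ccccc9)cc1OCc9ccccc9)cc6OCc9ccccc9)cc8OCc9ccccc9 | intermediate
50 | octamer diphenol (ring H: 4-OH, 3,5-OBn; ring G: 5-OH, 3,4-OBn; rings A–F perbenzylated) | Oc8c(OCc9ccccc9)cc(Oc7c(OCc9ccccc9)c(OCc9ccccc9)c(O)cc7Oc6c(OCc9ccccc9)cc(Oc5c(OCc9ccccc9)c(OCc9ccccc9)c(OCc9ccccc9)cc5Oc1c(OCc9ccccc9)cc(Oc2c(OCc9ccccc9)c(OCc9ccccc9)c(OCc9ccccc9)cc2Oc3cc(Oc4c(OCc9ccccc9)cc(OCc9ccccc9)cc4OCc9ccccc9)cc(OCc9ccccc9)c3OCc9ccccc9)cc1OCc9ccccc9)cc6OCc9ccccc9)cc8OCc9ccccc9 | intermediate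
51 | target octamer CNP0175816.0 (all twenty-one hydroxyls free) | Oc1cc(O)c(Oc2cc(O)c(O)c(Oc3cc(O)c(O)c(O)c3Oc3cc(O)c(Oc4cc(O)c(O)c(O)c4Oc4cc(O)c(Oc5cc(O)c(O)c(O)c5Oc5cc(O)c(O)c(O)c5)c(O)c4)c(O)c3)c2)c(O)c1 | target

## Step count and least certain steps

Total: 24 steps. Longest linear sequence: 21 steps (steps 2–4, 6–10 and 12–24, counted from phloroglucinol).

**Step 10 (key step; the same reaction recurs in steps 16 and 21).** The six-electron closure may be retarded because the aryloxy group on the Z double bond points into the closing ring. The dienylketene then lives long enough to be trapped by adventitious nucleophiles or to oligomerise, and the electron-rich hydroquinone monoether may be oxidised by air during isolation. The fallback sets out from 14 and returns at 23; it replaces the alkenyl by an alkynyl ring expansion, which has no inward substituent. Compound 14 is heated with trichloroethylene and K2CO3 in DMF to give the (E)-1,2-dichlorovinyl ether F1. Two equivalents of n-BuLi at −78 °C convert it into the lithium aryloxyacetylide, which adds to 3 and is quenched with NH4Cl to give the 4-(aryloxyethynyl)-4-hydroxycyclobutenone F2. Heating in toluene (alkynyl variant of the Moore rearrangement, via an enynylketene; closure to the six-membered ring must win over the five-membered alternative) should give the 2-aryloxy-5,6-bis(benzyloxy)-1,4-benzoquinone F3. Na2S2O4 reduces it to the hydroquinone F4, and TBSCl/imidazole should silylate the hydroxyl flanked by only one ortho oxygen, which gives 23.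

**Step 9 (and its repeats, steps 15 and 20).** Loss of lithium aryloxide from the vinyllithium by β-elimination, competing deprotonation at benzylic or vinylic C–H by t-BuLi, or incomplete silylation followed by anion-accelerated ring opening on warming would all lower the throughput. The fallback sets out from 14 and returns at 20; it uses an sp carbanion that cannot eliminate and sets the Z geometry afterwards. The dichlorovinyl ether F1 (made as above) is converted with n-BuLi into the lithium aryloxyacetylide, which is added to 3 and silylated in the flask with TBSOTf to give the 4-(aryloxyethynyl)-4-silyloxycyclobutenone F5. Semihydrogenation with H2 over Pd/CaCO3 poisoned with Pb(OAc)2 and quinoline (syn addition) then gives the Z enol ether 20. This route also bypasses the bromovinylation of step 8.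

**Step 12 (and its repeats, steps 17 and 22).** C–O reductive elimination may be slow for a phenoxide flanked by two ortho oxygens, so that hydrodebromination of 25 competes. Premature loss of the silyl group would allow arylation at the wrong oxygen. The fallback sets out from 23 and 25 and returns at 27; it replaces the palladium cycle by an oxidative copper coupling at room temperature without strong base. Compound 25 is borylated with B2(OH)4 under Pd(OAc)2/XPhos catalysis (KOAc, EtOH) to the (3,5-bis(benzyloxy)-4-formylphenyl)boronic acid F6. Chan–Lam coupling of F6 with 23 (Cu(OAc)2, pyridine, 4 Å molecular sieves, CH2Cl2, air) gives 26, which the same CsF/BnBr treatment converts into 27.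

**Step 24.** Incomplete hydrogenolysis of nineteen benzyl ethers, deactivation of the catalyst by adsorption of the polyphenol, and air oxidation of the product during isolation are the likely problems. The fallback sets out from 50 and returns at 51 and changes from reduction to Lewis-acid dealkylation: BCl3 with pentamethylbenzene as benzyl-cation scavenger in CH2Cl2 at −78 °C, followed by methanol quench under argon. It makes no new compound.

## Further compounds

F1 | step 10 | (E)-1,2-dichlorovinyl ether of 14, 1,2-bis(benzyloxy)-3-[(E)-1,2-dichlorovinyloxy]-5-[2,4,6-tris(benzyloxy)phenoxy]benzene | Cl/C=C(/Cl)Oc3cc(Oc4c(OCc9ccccc9)cc(OCc9ccccc9)cc4OCc9ccccc9)cc(OCc9ccccc9)c3OCc9ccccc9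
F2 | step 10 | racemic 4-[(A–B aryloxy)ethynyl]-2,3-bis(benzyloxy)-4-hydroxycyclobut-2-enone | O=C1C(OCc9ccccc9)=C(OCc9ccccc9)C1(O)C#COc3cc(Oc4c(OCc9ccccc9)cc(OCc9ccccc9)cc4OCc9ccccc9)cc(OCc9ccccc9)c3OCc9ccccc9
F3 | step 10 | 2-(A–B aryloxy)-5,6-bis(benzyloxy)-1,4-benzoquinone | O=C1C=C(Oc3cc(Oc4c(OCc9ccccc9)cc(OCc9ccccc9)cc4OCc9ccccc9)cc(OCc9ccccc9)c3OCc9ccccc9)C(=O)C(OCc9ccccc9)=C1OCc9ccccc9
F4 | step 10 | 5-(A–B aryloxy)-2,3-bis(benzyloxy)benzene-1,4-diol | Oc1cc(Oc3cc(Oc4c(OCc9ccccc9)cc(OCc9ccccc9)cc4OCc9ccccc9)cc(OCc9ccccc9)c3OCc9ccccc9)c(O)c(OCc9ccccc9)c1OCc9ccccc9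
F5 | step 9 | racemic 4-[(A–B aryloxy)ethynyl]-2,3-bis(benzyloxy)-4-(tert-butyldimethylsilyloxy)cyclobut-2-enone | O=C1C(OCc9ccccc9)=C(OCc9ccccc9)C1(O[Si](C)(C)C(C)(C)C)C#COc3cc(Oc4c(OCc9ccccc9)cc(OCc9ccccc9)cc4OCc9ccccc9)cc(OCc9ccccc9)c3OCc9ccccc9
F6 | step 12 | (3,5-bis(benzyloxy)-4-formylphenyl)boronic acid | O=Cc1c(OCc9ccccc9)cc(B(O)O)cc1OCc9ccccc9
F0 | step 24 | none | none
A1 | alternative 1 | octamer heptaphenol with fourteen benzyl ethers (free OH at ring A C4 and at C3, C4 of rings C, E, G) | Oc1cc(OCc9ccccc9)c(Oc2cc(OCc9ccccc9)c(OCc9ccccc9)c(Oc3cc(OCc9ccccc9)c(O)c(O)c3Oc3cc(OCc9ccccc9)c(Oc4cc(OCc9ccccc9)c(O)c(O)c4Oc4cc(OCc9ccccc9)c(Oc5cc(OCc9ccccc9)c(O)c(O)c5Oc5cc(OCc9ccccc9)c(OCc9ccccc9)c(OCc9ccccc9)c5)c(OCc9ccccc9)c4)c(OCc9ccccc9)c3)c2)c(OCc9ccccc9)c1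
A2 | alternative 1 | octamer heptaaldehyde with fourteen benzyl ethers (CHO at ring A C4 and at C3, C4 of rings C, E, G) | O=Cc1cc(OCc9ccccc9)c(Oc2cc(OCc9ccccc9)c(OCc9ccccc9)c(Oc3cc(OCc9ccccc9)c(C=O)c(C=O)c3Oc3cc(OCc9ccccc9)c(Oc4cc(OCc9ccccc9)c(C=O)c(C=O)c4Oc4cc(OCc9ccccc9)c(Oc5cc(OCc9ccccc9)c(C=O)c(C=O)c5Oc5cc(OCc9ccccc9)c(OCc9ccccc9)c(OCc9ccccc9)c5)c(OCc9ccccc9)c4)c(OCc9ccccc9)c3)c2)c(OCc9ccccc9)c1
A3 | alternative 2 | octamer with ring A as methyl 2,4,6-trihydroxybenzoate bearing the B–H aryloxy group at C3, rings B–H perbenzylated | COC(=O)c1c(O)cc(O)c(Oc2cc(OCc9ccccc9)c(OCc9ccccc9)c(Oc3cc(OCc9ccccc9)c(OCc9ccccc9)c(OCc9ccccc9)c3Oc3cc(OCc9ccccc9)c(Oc4cc(OCc9ccccc9)c(OCc9ccccc9)c(OCc9ccccc9)c4Oc4cc(OCc9ccccc9)c(Oc5cc(OCc9ccccc9)c(OCc9ccccc9)c(OCc9ccccc9)c5Oc5cc(OCc9ccccc9)c(OCc9ccccc9)c(OCc9ccccc9)c5)c(OCc9ccccc9)c4)c(OCc9ccccc9)c3)c2)c1O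
A4 | alternative 2 | dimethyl 4-(perbenzylated B–H aryloxy)-3,5-dioxoheptanedioate | COC(=O)CC(=O)C(Oc2cc(OCc9ccccc9)c(OCc9ccccc9)c(Oc3cc(OCc9ccccc9)c(OCc9ccccc9)c(OCc9ccccc9)c3Oc3cc(OCc9ccccc9)c(Oc4cc(OCc9ccccc9)c(OCc9ccccc9)c(OCc9ccccc9)c4Oc4cc(OCc9ccccc9)c(Oc5cc(OCc9ccccc9)c(OCc9ccccc9)c(OCc9ccccc9)c5Oc5cc(OCc9ccccc9)c(OCc9ccccc9)c(OCc9ccccc9)c5)c(OCc9ccccc9)c4)c(OCc9ccccc9)c3)c2)C(=O)CC(=O)OC
A5 | alternative 3 | octamer with free C5–OH on ring E, all other hydroxyls benzylated | c9ccccc9COc1cc(OCc9ccccc9)c(Oc2cc(OCc9ccccc9)c(OCc9ccccc9)c(Oc3cc(OCc9ccccc9)c(OCc9ccccc9)c(OCc9ccccc9)c3Oc3cc(OCc9ccccc9)c(Oc4cc(O)c(OCc9ccccc9)c(OCc9ccccc9)c4Oc4cc(OCc9ccccc9)c(Oc5cc(OCc9ccccc9)c(OCc9ccccc9)c(OCc9ccccc9)c5Oc5cc(OCc9ccccc9)c(OCc9ccccc9)c(OCc9ccccc9)c5)c(OCc9ccccc9)c4)c(OCc9ccccc9)c3)c2)c(OCc9ccccc9)c1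
A6 | alternative 3 | racemic 2-(perbenzylated F–H aryloxy)-3,4-bis(benzyloxy)cyclobut-2-enone | O=C1C(Oc4cc(OCc9ccccc9)c(Oc5cc(OCc9ccccc9)c(OCc9ccccc9)c(OCc9ccccc9)c5Oc5cc(OCc9ccccc9)c(OCc9ccccc9)c(OCc9ccccc9)c5)c(OCc9ccccc9)c4)=C(OCc9ccccc9)C1OCc9ccccc9
A7 | alternative 3 | ethynyl ether of the perbenzylated A–D tetramer (ring D C4–O–C≡CH) | c9ccccc9COc1cc(OCc9ccccc9)c(Oc2cc(OCc9ccccc9)c(OCc9ccccc9)c(Oc3cc(OCc9ccccc9)c(OCc9ccccc9)c(OCc9ccccc9)c3Oc3cc(OCc9ccccc9)c(OC#C)c(OCc9ccccc9)c3)c2)c(OCc9ccccc9)c1
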